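Remarks on the chemistry: ethyl 2-isopropylacetoacetate (14) is taken as a purchasable starting material (it is the isopropylation product of ethyl acetoacetate). The sense of induction of the copper–carbene catalyst in step 1 is not predicted here; the ligand enantiomer is the one that gives (3R)-5. Compound 21 is drawn as one enol tautomer.

## Analysis of the target

The target 25 is a ring-A-seco abietane. A cyclohexenone ring B is fused through the C8=C9 bond to a fully substituted 2-hydroxy-1,4-benzoquinone ring C, and the carbons of the lost ring A remain as an isopropenyl group on C5 and a CH2CH2CO2Me chain on C10. Numbering used throughout: ring B is C5 (CH), C6 (CH2), C7 (C=O), C8, C9, C10 (quaternary, CH3 and ester chain); ring C is C8, C9, C11 (C=O next to C9), C12 (C–OH), C13 (C–isopropyl), C14 (C=O next to C8). There are two stereocentres, the tertiary C5 and the adjacent quaternary C10, both S, with the C10 methyl cis to the isopropenyl group and the ester chain trans to it. The sensitive functions are the acidic, redox-active hydroxyquinone, the vinylogous tricarbonyl it forms with the C7 ketone, the acid- and oxidant-sensitive 1,1-disubstituted alkene, and the methyl ester (hydrolysis, enolisation, Claisen chemistry). The difficulties are a quaternary centre beside a tertiary one, a ring C in which every carbon is substituted and three carry oxygen, and the need to tell the two ring-B carbonyl carbons C7 and C9 apart. The strategy rests on the 1,3-relationship of the C12 and C14 oxygens with the isopropyl carbon C13 between them: read as a resorcinol, ring C is the aldol fold of a chain C14(=O)–C13H(iPr)–C12(=O)–C11H3 attached to C8, with the ring-B carbonyl C9 as acceptor. C11 stays unsubstituted in that resorcinol and lies para to the C14 hydroxyl, which is where a final phenol oxidation brings in the last quinone oxygen.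

## Retrosynthetic reasoning

25 to 24. The C11–O bond is cut first. The quinone is the most fragile part of the molecule and is best made last; resorcinol 24 has a single free ring position, C11, para to the C14 hydroxyl and ortho to the C12 hydroxyl, so a radical phenol oxidation can only give the 2-hydroxy-1,4-quinone of 25.

24 to 23. The C7 ketone is masked as its cyclic ketal in 23. The mask is needed one step earlier, and its removal is easy because the ketal carbon is benzylic and flanked by ortho and para hydroxyls.

23 to 21 (key disconnection). The C9–C11 bond of ring C is cut, with rehydration and dearomatisation, to triketone 21. This is the retro-aldol of a resorcinol. It is chosen over other ring-C bonds because it removes a whole ring and returns to a chain whose carbons already sit at the right oxidation levels, with isopropyl on the central carbon. Because C7 is a ketal in 21, C9 is the only ring carbonyl the methyl carbon C11 can reach through a six-membered transition state, so the fold is unambiguous. The forward reaction has to make C11 attack a hindered ketone and then aromatise.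

21 to 20 to 13 + 17. The C8–C14 bond is cut. A direct acyl donor with the C12 ketone in place would carry an acidic C13–H that quenches the enolate. Stepwise acylation followed by acetylation at C13 would need a dianion, which would expel the C7 ketal oxygen and compete with the ester α-protons. The chain is therefore brought in as aldehyde 17, with C14 at the aldehyde level and C12 as a silyl-protected carbinol; an aldol at −78 °C gives diol 20 after desilylation, and one double oxidation gives 21. The enolate of 13 is only formed cold and trapped at once; after oxidation C8 sits between two carbonyls and the ketal is no longer at risk.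

17 to 16 to 15 to 14. The aldehyde is reached from β-keto ester 14 by ketone reduction, silylation and partial ester reduction, without forming any C–C bond.

13 to 12 to 11 to 10 to 9. The C7 oxygen is removed. Ketal 13 comes from 1,3-dione 12 at the less hindered carbonyl (C9 is shielded by the quaternary C10). Dione 12 comes from epoxy ketone 11 by redox-neutral isomerisation, 11 from enone 10, and 10 from ketone 9 by dehydrogenation, which can only go towards C8 because C10 has no hydrogen.

9 to 5 + 6. The C10–CH2 bond is cut. A Michael addition of the more substituted α-carbon of 5 to acrylate 6 delivers the ester chain at its final oxidation level and sets the quaternary centre. The acceptor enters anti to the neighbouring isopropenyl group, which is the relative configuration of 25.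

5 to 2 + 1. The C5–isopropenyl bond is cut. A catalytic asymmetric conjugate addition of the Grignard reagent 3, made from 1, to enone 2 sets the only stereocentre that is not substrate-controlled.

## Alternatives that were turned down

Alternative 1: dearomatising three-component addition to a naphthalene. Here ring C and the ring-B carbons are bought as an aromatic: the chiral naphthyl oxazoline A1 would take up an isopropenyl-lithium reagent at the carbon that becomes C5, and the resulting aza-enolate would be alkylated at C10 by a protected 3-hydroxypropyl iodide, giving dihydronaphthalene A2 with both stereocentres set trans in one operation.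
- In its favour: stereocontrol by a proven auxiliary, no hindered ring closure, and a C7 oxygen already present as an enol ether. On convergence and on the security of ring C it is stronger than the chosen route.
- Against it: A1, with three methoxy groups and an isopropyl group in a defined pattern, is a multistep target in itself, and its electron-rich ring is a poor acceptor for the organolithium.
- After the key step the oxazoline carbon must be reduced all the way to the C10 methyl, the silyloxypropyl chain oxidised to the ester, and three methyl ethers cleaved beside an isopropenyl group before the quinone can be made.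
- The chosen route has methyl and ester chain at their final oxidation levels from step 2 and needs two steps after ring C is closed.

Alternative 2: catalytic asymmetric Diels–Alder for ring B. Dienal A3 would react through its α,β double bond with silyloxydiene A4 under a chiral boron Lewis acid to give cyclohexene A5, in which C10 (methyl, formyl), C5 (isopropenyl), the C9 oxygen and a C7=C8 double bond are all present.
- In its favour: both stereocentres from one catalytic event, with the E geometry of A3 translating into the correct methyl/isopropenyl cis relationship, and ring B arriving already unsaturated where the chosen route needs a dehydrogenation.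
- Against it: A3 is a trisubstituted, cross-conjugated dienophile of low reactivity that can also react as a diene with itself.
- The formyl group must be homologated by two carbons and the new alkene reduced selectively beside two others, which costs more steps than the one acrylate addition of the chosen route.
- Ring C would still have to be built afterwards, so this alternative changes only the first steps and does not shorten the sequence.

Alternative 3: cyclobutenone ring expansion for ring C. A ring-B vinyl metal (at C9) would add to a squarate-derived cyclobutenedione to give cyclobutenone A6; heating opens it to a dienylketene that closes between C14 and C8 to hydroquinone A7, with the C7 ketal and a silyl ether chain as spectators.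
- In its favour: neutral thermal conditions, a regiochemistry fixed by the squarate, and all three ring-C oxygens, including the one on C11, delivered at once. It is stronger than the chosen route on the reliability of ring-C formation and needs no late phenol oxidation to reach the quinone level.
- Against it: the vinyl metal at C9 must be generated next to a quaternary carbon and in the presence of a ketal.
- The ester cannot be carried through organolithium chemistry, so the chain must later be oxidised from an alcohol in the presence of a quinone.
- The C12 isopropyl ether must also be cleaved.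
- The chosen route needs no organometallic after step 1, uses cheap reagents and reaches the target in two steps from the ring-C product.

Key step: step 12

## Route

Step 1
Reactants: 1 2-bromopropene; 2 2-methylcyclohex-2-en-1-one
Product: 5 (3R)-2-methyl-3-(prop-1-en-2-yl)cyclohexan-1-one (cis/trans mixture at C2), via isopropenylmagnesium bromide 3 (not isolated), via bromomagnesium enolate 4 (not isolated)
Conditions: Mg, THF, 40 °C; then 2, Cu(OTf)2 (3 mol %), chiral imidazolinium carbene precursor (4 mol %), Et2O, −30 °C; aq. NH4Cl
Reagents that add atoms: none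
Why: Copper-catalysed asymmetric conjugate addition of a Grignard reagent to an α-substituted cyclic enone, a known reaction class; the chiral carbene–copper complex selects the enone face and so sets C5 (3R in 5), while C2 stays epimerisable and is fixed only in step 2.

Step 2
Reactants: 5 (3R)-2-methyl-3-(prop-1-en-2-yl)cyclohexan-1-one; 6 methyl acrylate
Product: 9 methyl 3-[(1S,6S)-1-methyl-2-oxo-6-(prop-1-en-2-yl)cyclohexyl]propanoate, via ketimine 7 (not isolated), via alkylated ketimine 8 (not isolated)
Conditions: (S)-1-phenylethylamine, 4 Å molecular sieves, toluene, 60 °C; then 6, THF, 40 °C; then 20% aq. AcOH, 25 °C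
Reagents that add atoms: none
Why: Michael addition of a chiral imine through its more substituted secondary enamine tautomer (d'Angelo reaction), which alkylates at the methyl-bearing carbon under neutral conditions without acrylate oligomerisation; the acrylate enters anti to the neighbouring isopropenyl group and the (S)-auxiliary, by its facial preference in 2-methylcyclohexanone imines, reinforces this, so C10 is set S with the methyl cis to isopropenyl.

Step 3
Reactants: 9 methyl 3-[(1S,6S)-1-methyl-2-oxo-6-(prop-1-en-2-yl)cyclohexyl]propanoate
Product: 10 methyl 3-[(1S,6S)-1-methyl-2-oxo-6-(prop-1-en-2-yl)cyclohex-3-en-1-yl]propanoate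
Conditions: IBX (2 equiv), DMSO–toluene, 70 °C
Reagents that add atoms: none
Why: IBX dehydrogenation of a ketone to the enone; only C8 is enolisable because C10 is quaternary, so the C7=C8 enone is the only regioisomer, and the ester and the isopropenyl group are inert to IBX.

Step 4
Reactants: 10 methyl 3-[(1S,6S)-1-methyl-2-oxo-6-(prop-1-en-2-yl)cyclohex-3-en-1-yl]propanoate
Product: 11 methyl 3-[(3S,4S)-3-methyl-2-oxo-4-(prop-1-en-2-yl)-7-oxabicyclo[4.1.0]heptan-3-yl]propanoate (epoxide diastereomers)
Conditions: t-BuOOH, DBU, CH2Cl2, 0 → 25 °C
Reagents that add atoms: tert-butyl hydroperoxide, CC(C)(C)OO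
Why: Nucleophilic (Weitz–Scheffer) epoxidation attacks only the electron-poor enone double bond, not the isopropenyl group, and the anhydrous base spares the ester; both epoxide diastereomers converge in step 5.

Step 5
Reactants: 11 methyl 3-[(3S,4S)-3-methyl-2-oxo-4-(prop-1-en-2-yl)-7-oxabicyclo[4.1.0]heptan-3-yl]propanoate
Product: 12 methyl 3-[(1S,6S)-1-methyl-2,4-dioxo-6-(prop-1-en-2-yl)cyclohexyl]propanoate
Conditions: Pd(PPh3)4 (5 mol %), dppe (5 mol %), toluene, 100 °C
Reagents that add atoms: none
Why: Known isomerisation of an α,β-epoxy ketone to a 1,3-diketone by zerovalent palladium (oxidative addition into the Cα–O bond, then β-hydride elimination from C7); it is redox-neutral and installs the C7 carbonyl without touching alkene or ester.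

Step 6
Reactants: 12 methyl 3-[(1S,6S)-1-methyl-2,4-dioxo-6-(prop-1-en-2-yl)cyclohexyl]propanoate
Product: 13 methyl 3-[(8S,9S)-8-methyl-7-oxo-9-(prop-1-en-2-yl)-1,4-dioxaspiro[4.5]decan-8-yl]propanoate
Conditions: HOCH2CH2OH (1.5 equiv), PPTS (cat.), benzene, reflux, Dean–Stark
Reagents that add atoms: ethylene glycol, OCCO
Why: Acid-catalysed mono-ketalisation of a cyclic 1,3-dione with water removal; C9 is shielded by the quaternary C10, so the glycol condenses at C7, and the hydroxyethyl enol ether formed first closes to the spiroketal by intramolecular addition.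

Step 7
Reactants: 14 ethyl 2-isopropylacetoacetate
Product: 15 ethyl 3-hydroxy-2-(propan-2-yl)butanoate (racemic diastereomer mixture)
Conditions: NaBH4, EtOH, 0 °C
Reagents that add atoms: none
Why: Borohydride reduction of the ketone of a β-keto ester leaves the ester untouched; the stereoisomer mixture is irrelevant because both centres are later oxidised or made aromatic.

Step 8
Reactants: 15 ethyl 3-hydroxy-2-(propan-2-yl)butanoate
Product: 16 ethyl 2-(propan-2-yl)-3-(triethylsilyloxy)butanoate
Conditions: Et3SiCl, imidazole, DMF, 25 °C
Reagents that add atoms: chlorotriethylsilane, CC[Si](Cl)(CC)CC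
Why: Standard silylation of a secondary alcohol; it removes the O–H that would quench the enolate in step 10 and the ether is later cleaved by fluoride without acid.

Step 9
Reactants: 16 ethyl 2-(propan-2-yl)-3-(triethylsilyloxy)butanoate
Product: 17 2-(propan-2-yl)-3-(triethylsilyloxy)butanal
Conditions: iBu2AlH, CH2Cl2, −78 °C; aq. potassium sodium tartrate
Reagents that add atoms: none
Why: Partial reduction of an ester to the aldehyde with iBu2AlH at −78 °C; the tetrahedral aluminium hemiacetal of this α-branched β-silyloxy ester persists until work-up.

Step 10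
Reactants: 13 methyl 3-[(8S,9S)-8-methyl-7-oxo-9-(prop-1-en-2-yl)-1,4-dioxaspiro[4.5]decan-8-yl]propanoate; 17 2-(propan-2-yl)-3-(triethylsilyloxy)butanal
Product: 20 methyl 3-[(8S,9S)-6-[1,3-dihydroxy-2-(propan-2-yl)butyl]-8-methyl-7-oxo-9-(prop-1-en-2-yl)-1,4-dioxaspiro[4.5]decan-8-yl]propanoate (diastereomer mixture at the four new centres), via lithium enolate 18 (not isolated), via triethylsilyl aldol adduct 19 (not isolated)
Conditions: LiN(SiMe3)2 (1.05 equiv), THF, −78 °C; 17, −78 °C; AcOH; then Bu4NF–AcOH (1:1), THF, 0 °C
Reagents that add atoms: none
Why: Lithium enolate aldol addition: the amide base deprotonates C8, the only enolisable ketone position, in preference to the ester, and the aldehyde traps the enolate at −78 °C, where β-alkoxy enolates are known to resist loss of the β-oxygen; buffered fluoride then frees the C12 hydroxyl, and the new stereocentres need no control because steps 11 and 12 erase them.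

Step 11
Reactants: 20 methyl 3-[(8S,9S)-6-[1,3-dihydroxy-2-(propan-2-yl)butyl]-8-methyl-7-oxo-9-(prop-1-en-2-yl)-1,4-dioxaspiro[4.5]decan-8-yl]propanoate
Product: 21 methyl 3-[(8S,9S)-8-methyl-7-oxo-6-[3-oxo-2-(propan-2-yl)butanoyl]-9-(prop-1-en-2-yl)-1,4-dioxaspiro[4.5]decan-8-yl]propanoate (enolised triketone with C7 ketal)
Conditions: Dess–Martin periodinane (2.5 equiv), NaHCO3, CH2Cl2, 0 → 25 °C
Reagents that add atoms: none
Why: Dess–Martin oxidation of both secondary alcohols gives the 1,3,5-tricarbonyl chain under buffered, near-neutral conditions that keep the ketal; once C8 lies between two carbonyls its enolate is too stabilised to expel the ketal oxygen.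

Step 12
Reactants: 21 methyl 3-[(8S,9S)-8-methyl-7-oxo-6-[3-oxo-2-(propan-2-yl)butanoyl]-9-(prop-1-en-2-yl)-1,4-dioxaspiro[4.5]decan-8-yl]propanoate
Product: 23 methyl 3-[(1'S,2'S)-5',7'-dihydroxy-1'-methyl-6'-(propan-2-yl)-2'-(prop-1-en-2-yl)-2',3'-dihydro-1'H-spiro[[1,3]dioxolane-2,4'-naphthalen]-1'-yl]propanoate, via aldol adduct 22 (not isolated)
Conditions: Cs2CO3 (1.5 equiv), MeOH, 25 → 45 °C; then AcOH–NaOAc buffer (pH 5), 25 °C
Reagents that add atoms: none
Why: The carbonate sets up the triketone monoanion; through the minor tautomer in which the terminal methyl ketone is enolised, C11 adds to the C9 carbonyl and gives the 5-hydroxycyclohexane-1,3-dione 22, which loses water on partial neutralisation and tautomerises to the resorcinol. The closest known reaction is the base-mediated cyclisation of 1,3,5-triketones to resorcinols, the polyketide-type aldol aromatisation. Ring C closes by a 6-(enolendo)-exo-trig aldol that forms the C9–C11 bond. No stereocentre is created in the product, since the transient centres of 22 vanish on aromatisation and C5 and C10 are not enolisable. The step needs C-cyclisation at C9 and not at C7, which the ketal secures by leaving C9 as the only ring carbonyl within reach of C11. It also needs carbon attack in preference to pyranone formation through oxygen, which is an acid pathway and is avoided by completing the aldol under base before the buffer is added. The side-chain ester is protected by the choice of carbonate in methanol, where ester exchange is degenerate and the base is too weak to enolise the ester or to drive a Claisen closure, whose bridged product could not be stabilised as an enolate anyway. The hindrance at C9, flanked by the quaternary C10, is the situation met in Robinson-type annulations that create angular methyl groups, and aromatisation makes the closure irreversible; should the ketal be lost in the buffer, the material simply converges with 24.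

Step 13
Reactants: 23 methyl 3-[(1'S,2'S)-5',7'-dihydroxy-1'-methyl-6'-(propan-2-yl)-2'-(prop-1-en-2-yl)-2',3'-dihydro-1'H-spiro[[1,3]dioxolane-2,4'-naphthalen]-1'-yl]propanoate
Product: 24 methyl 3-[(1S,2S)-5,7-dihydroxy-1-methyl-4-oxo-6-(propan-2-yl)-2-(prop-1-en-2-yl)-1,2,3,4-tetrahydronaphthalen-1-yl]propanoate
Conditions: 80% aq. AcOH, THF, 40 °C
Reagents that add atoms: water, O
Why: Acid hydrolysis of a ketal whose oxocarbenium ion is benzylic and stabilised by the ortho and para hydroxyls, so aqueous acetic acid is enough and the isopropenyl group and the ester survive.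

Step 14
Reactants: 24 methyl 3-[(1S,2S)-5,7-dihydroxy-1-methyl-4-oxo-6-(propan-2-yl)-2-(prop-1-en-2-yl)-1,2,3,4-tetrahydronaphthalen-1-yl]propanoate
Product: 25 methyl 3-[(1S,2S)-7-hydroxy-1-methyl-4,5,8-trioxo-6-(propan-2-yl)-2-(prop-1-en-2-yl)-1,2,3,4,5,8-hexahydronaphthalen-1-yl]propanoate (target)
Conditions: (KSO3)2NO (2.5 equiv), KH2PO4 buffer, H2O–acetone, 0 → 25 °C
Reagents that add atoms: potassium nitrosodisulfonate (Fremy's salt), [K+].[K+].[O]N(S(=O)(=O)[O-])S(=O)(=O)[O-]
Why: Teuber oxidation: the nitroxyl radical forms the phenoxyl radical and a second equivalent delivers oxygen to C11, the only free ring position (para to the C14 hydroxyl, ortho to the C12 hydroxyl), giving the 2-hydroxy-1,4-quinone directly; no stereocentre is involved.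

## Compound list

1 | 2-bromopropene | C=C(C)Br | starting material
2 | 2-methylcyclohex-2-en-1-one | CC1=CCCCC1=O | starting material
3 | isopropenylmagnesium bromide | C=C(C)[Mg]Br | intermediate
4 | bromomagnesium enolate of 5 | C=C(C)[C@@H]1CCCC(O[Mg]Br)=C1C | intermediate
5 | (3R)-2-methyl-3-(prop-1-en-2-yl)cyclohexan-1-one | C=C(C)[C@@H]1CCCC(=O)C1C | intermediate
6 | methyl acrylate | C=CC(=O)OC | starting material
7 | (S)-N-(1-phenylethyl) ketimine of 5 | C=C(C)[C@@H]1CCCC(=N[C@@H](C)c2ccccc2)C1C | intermediate
8 | (S)-N-(1-phenylethyl) ketimine of 9 | C=C(C)[C@@H]1CCCC(=N[C@@H](C)c2ccccc2)[C@@]1(C)CCC(=O)OC | intermediate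
9 | methyl 3-[(1S,6S)-1-methyl-2-oxo-6-(prop-1-en-2-yl)cyclohexyl]propanoate | C=C(C)[C@@H]1CCCC(=O)[C@@]1(C)CCC(=O)OC | intermediate
10 | methyl 3-[(1S,6S)-1-methyl-2-oxo-6-(prop-1-en-2-yl)cyclohex-3-en-1-yl]propanoate | C=C(C)[C@@H]1CC=CC(=O)[C@@]1(C)CCC(=O)OC | intermediate
11 | methyl 3-[(3S,4S)-3-methyl-2-oxo-4-(prop-1-en-2-yl)-7-oxabicyclo[4.1.0]heptan-3-yl]propanoate | C=C(C)[C@@H]1CC2OC2C(=O)[C@@]1(C)CCC(=O)OC | intermediate
12 | methyl 3-[(1S,6S)-1-methyl-2,4-dioxo-6-(prop-1-en-2-yl)cyclohexyl]propanoate | C=C(C)[C@@H]1CC(=O)CC(=O)[C@@]1(C)CCC(=O)OC | intermediate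
13 | methyl 3-[(8S,9S)-8-methyl-7-oxo-9-(prop-1-en-2-yl)-1,4-dioxaspiro[4.5]decan-8-yl]propanoate | C=C(C)[C@@H]1CC2(OCCO2)CC(=O)[C@@]1(C)CCC(=O)OC | intermediate
14 | ethyl 2-isopropylacetoacetate | CCOC(=O)C(C(C)C)C(C)=O | starting material
15 | ethyl 3-hydroxy-2-(propan-2-yl)butanoate | CCOC(=O)C(C(C)C)C(C)O | intermediate
16 | ethyl 2-(propan-2-yl)-3-(triethylsilyloxy)butanoate | CCOC(=O)C(C(C)C)C(C)O[Si](CC)(CC)CC | intermediate
17 | 2-(propan-2-yl)-3-(triethylsilyloxy)butanal | O=CC(C(C)C)C(C)O[Si](CC)(CC)CC | intermediate
18 | lithium enolate of 13 | C=C(C)[C@@H]1CC2(OCCO2)C=C(O[Li])[C@@]1(C)CCC(=O)OC | intermediate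
19 | triethylsilyl aldol adduct (C14 hydroxyl free, C12 silyl ether) | C=C(C)[C@@H]1CC2(OCCO2)C(C(O)C(C(C)C)C(C)O[Si](CC)(CC)CC)C(=O)[C@@]1(C)CCC(=O)OC | intermediate
20 | methyl 3-[(8S,9S)-6-[1,3-dihydroxy-2-(propan-2-yl)butyl]-8-methyl-7-oxo-9-(prop-1-en-2-yl)-1,4-dioxaspiro[4.5]decan-8-yl]propanoate | C=C(C)[C@@H]1CC2(OCCO2)C(C(O)C(C(C)C)C(C)O)C(=O)[C@@]1(C)CCC(=O)OC | intermediate
21 | methyl 3-[(8S,9S)-8-methyl-7-oxo-6-[3-oxo-2-(propan-2-yl)butanoyl]-9-(prop-1-en-2-yl)-1,4-dioxaspiro[4.5]decan-8-yl]propanoate, enol form | C=C(C)[C@@H]1CC2(OCCO2)C(C(=O)/C(C(C)C)=C(\O)C)=C(O)[C@@]1(C)CCC(=O)OC | intermediate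
22 | aldol adduct: C9 tertiary carbinol with 1,3-dione ring C, C7 ketal | C=C(C)[C@@H]1CC2(OCCO2)C3C(=O)C(C(C)C)C(=O)CC3(O)[C@@]1(C)CCC(=O)OC | intermediate
23 | methyl 3-[(1'S,2'S)-5',7'-dihydroxy-1'-methyl-6'-(propan-2-yl)-2'-(prop-1-en-2-yl)-2',3'-dihydro-1'H-spiro[[1,3]dioxolane-2,4'-naphthalen]-1'-yl]propanoate | C=C(C)[C@@H]1CC2(OCCO2)c2c(O)c(C(C)C)c(O)cc2[C@@]1(C)CCC(=O)OC | intermediate
24 | methyl 3-[(1S,2S)-5,7-dihydroxy-1-methyl-4-oxo-6-(propan-2-yl)-2-(prop-1-en-2-yl)-1,2,3,4-tetrahydronaphthalen-1-yl]propanoate | C=C(C)[C@@H]1CC(=O)c2c(O)c(C(C)C)c(O)cc2[C@@]1(C)CCC(=O)OC | intermediate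
25 | methyl 3-[(1S,2S)-7-hydroxy-1-methyl-4,5,8-trioxo-6-(propan-2-yl)-2-(prop-1-en-2-yl)-1,2,3,4,5,8-hexahydronaphthalen-1-yl]propanoate | C=C(C)[C@@H]1CC(=O)C2=C(C(=O)C(O)=C(C(C)C)C2=O)[C@@]1(C)CCC(=O)OC | target

## Step count and risk

Total step count: 14. Longest linear sequence: 11 (steps 1–6 and 10–14); steps 7–9 make the side-chain aldehyde.

Least certain steps:

Step 12 (key step). Most likely failure: the C11 enolate does not add to C9, which is neopentyl and, as part of the C9/C14 enolate system, electron-rich. Slower processes then take over: methanolysis of the acetyl group (retro-Claisen) under base, or oxygen cyclisation to the pyranone once the buffer is added. Fallback, from 19 back to 22: make the C9–C11 bond while C14 is still a protected carbinol, so that C9 is an isolated ketone.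
- Adduct 19 is isolated and its free C14 hydroxyl silylated (tBuMe2SiOTf, 2,6-lutidine, −78 °C) to the bis-silyl ether F1.
- The triethylsilyl group is removed selectively (HF·pyridine buffered with pyridine, 0 °C) to the C12 alcohol F2, and Dess–Martin oxidation gives the methyl ketone F3.
- KN(SiMe3)2 at −78 °C forms the kinetic methyl enolate, which closes onto C9 to the β-hydroxy ketone F4.
- Bu4NF frees the C14 alcohol (diol F5), and Dess–Martin oxidation of that secondary alcohol gives 22, which dehydrates to 23 under the buffer of step 12.

Step 10. Most likely failure: β-elimination of the ketal oxygen from the C8 enolate before the hindered enolate meets the α-branched aldehyde, or reversal of the aldol during desilylation. Fallback, from 13 back to 19: avoid a free metal enolate in the C–C bond-forming event. LiN(iPr)2 is added to 13 in the presence of Me3SiCl at −78 °C (internal quench) to give the trimethylsilyl enol ether F6, which undergoes a Mukaiyama aldol addition with 17 (BF3·OEt2, CH2Cl2, −78 °C) to give 19 after work-up.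

Step 6. Most likely failure: the reaction stops at the hydroxyethyl enol ether, or acid at reflux isomerises the isopropenyl double bond into conjugation, which would destroy C5. Fallback, from 12 back to 13, without hot acid:
- (COCl)2 with catalytic DMF converts 12 into the β-chloro enone F7, with chloride on the less hindered C7.
- The monosodium salt of ethylene glycol (NaH, excess glycol, THF) replaces chloride by addition–elimination to give the hydroxyethyl vinylogous ester F8.
- PPTS in CH2Cl2 at 25 °C closes F8 to 13.

Step 1. Most likely failure: insufficient enantioselectivity with an sp2-branched Grignard reagent, or competing 1,2-addition. Fallback, from 2 and 3 back to 9: move the stereocontrol to the auxiliary. An achiral addition (CuI catalyst, Me3SiCl, THF, −40 °C) gives the racemic ketone F9, which is submitted to the conditions of step 2. The imine of the (3R) enantiomer is the matched one and alkylates faster, so stopping at partial conversion gives 9 after hydrolysis and leaves the (3S) ketone F10 (kinetic resolution, at most half of the material).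

Step 14. Most likely failure: slow oxidation, because in 24 the ring is deactivated by the C7 acyl group and the C14 hydroxyl is hydrogen-bonded to it, with over-oxidation on forcing. Fallback, from 23 back to 25: change the order. The electron-rich ketal 23 is oxidised with (KSO3)2NO to the ketal hydroxyquinone F11, and the ketal is then removed with aqueous acetic acid to give 25.

## Further compounds

F1 | step 12 | bis-silyl ether of 19 (C14 tert-butyldimethylsilyl ether, C12 triethylsilyl ether) | C=C(C)[C@@H]1CC2(OCCO2)C(C(O[Si](C)(C)C(C)(C)C)C(C(C)C)C(C)O[Si](CC)(CC)CC)C(=O)[C@@]1(C)CCC(=O)OC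
F2 | step 12 | C12 alcohol with C14 tert-butyldimethylsilyl ether | C=C(C)[C@@H]1CC2(OCCO2)C(C(O[Si](C)(C)C(C)(C)C)C(C(C)C)C(C)O)C(=O)[C@@]1(C)CCC(=O)OC
F3 | step 12 | C12 methyl ketone with C14 tert-butyldimethylsilyl ether | C=C(C)[C@@H]1CC2(OCCO2)C(C(O[Si](C)(C)C(C)(C)C)C(C(C)C)C(C)=O)C(=O)[C@@]1(C)CCC(=O)OC
F4 | step 12 | cyclised β-hydroxy ketone (C9 carbinol, C12 ketone, C14 silyl ether) | C=C(C)[C@@H]1CC2(OCCO2)C3C(O[Si](C)(C)C(C)(C)C)C(C(C)C)C(=O)CC3(O)[C@@]1(C)CCC(=O)OC
F5 | step 12 | cyclised diol (C9 and C14 carbinols, C12 ketone) | C=C(C)[C@@H]1CC2(OCCO2)C3C(O)C(C(C)C)C(=O)CC3(O)[C@@]1(C)CCC(=O)OC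
F6 | step 10 | trimethylsilyl enol ether of 13 | C=C(C)[C@@H]1CC2(OCCO2)C=C(O[Si](C)(C)C)[C@@]1(C)CCC(=O)OC
F7 | step 6 | methyl 3-[(1S,6S)-4-chloro-1-methyl-2-oxo-6-(prop-1-en-2-yl)cyclohex-3-en-1-yl]propanoate | C=C(C)[C@@H]1CC(Cl)=CC(=O)[C@@]1(C)CCC(=O)OC
F8 | step 6 | methyl 3-[(1S,6S)-4-(2-hydroxyethoxy)-1-methyl-2-oxo-6-(prop-1-en-2-yl)cyclohex-3-en-1-yl]propanoate | C=C(C)[C@@H]1CC(OCCO)=CC(=O)[C@@]1(C)CCC(=O)OC
F9 | step 1 | racemic 2-methyl-3-(prop-1-en-2-yl)cyclohexan-1-one | C=C(C)C1CCCC(=O)C1C
F10 | step 1 | (3S)-2-methyl-3-(prop-1-en-2-yl)cyclohexan-1-one (unreacted enantiomer) | C=C(C)[C@H]1CCCC(=O)C1C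
F11 | step 14 | C7 ethylene ketal of the target hydroxyquinone | C=C(C)[C@@H]1CC2(OCCO2)C2=C(C(=O)C(O)=C(C(C)C)C2=O)[C@@]1(C)CCC(=O)OC
A1 | alternative 1 | 4-tert-butyl-2-[4,5,7-trimethoxy-6-(propan-2-yl)naphthalen-1-yl]-4,5-dihydrooxazole | COc1ccc(C2=N[C@H](C(C)(C)C)CO2)c2cc(OC)c(C(C)C)c(OC)c12
A2 | alternative 1 | 1,2-dihydronaphthalene with oxazoline and 3-(tert-butyldimethylsilyloxy)propyl on C1 and isopropenyl on C2 | C=C(C)[C@@H]1C=C(OC)c2c(OC)c(C(C)C)c(OC)cc2[C@@]1(C3=N[C@H](C(C)(C)C)CO3)CCCO[Si](C)(C)C(C)(C)C
A3 | alternative 2 | (E)-2,4-dimethylpenta-2,4-dienal | C=C(C)/C=C(\C)C=O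
A4 | alternative 2 | (E)-1-(tert-butyldimethylsilyloxy)buta-1,3-diene | C=C/C=C/O[Si](C)(C)C(C)(C)C
A5 | alternative 2 | 2-(tert-butyldimethylsilyloxy)-1-methyl-6-(prop-1-en-2-yl)cyclohex-3-ene-1-carbaldehyde | C=C(C)[C@@H]1CC=C[C@@H](O[Si](C)(C)C(C)(C)C)[C@@]1(C)C=O
A6 | alternative 3 | 4-hydroxy-4-(ring-B cyclohexenyl)-3-isopropoxy-2-isopropylcyclobut-2-en-1-one with C7 ketal and silyl ether chain | C=C(C)[C@@H]1CC2(OCCO2)C=C(C2(O)C(OC(C)C)=C(C(C)C)C2=O)[C@@]1(C)CCCO[Si](C)(C)C(C)(C)C
A7 | alternative 3 | ring-C hydroquinone with C12 isopropyl ether, C13 isopropyl, C7 ketal and silyl ether chain | C=C(C)[C@@H]1CC2(OCCO2)c2c(O)c(C(C)C)c(OC(C)C)c(O)c2[C@@]1(C)CCCO[Si](C)(C)C(C)(C)C
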